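Ring atoms are numbered C1–C6 as in the target for every monocyclic compound. Compound numbers 1–19 are those of the compound list and are used throughout.

## Analysis of the target

- Target 19 is a cyclohex-3-ene (C3=C4) with a quaternary C1 (methyl and a 2-carboxyethyl chain), a C2 methine carrying a CH2–O–aryl arm (the 7-oxygen of a coumarin), a methyl on C3, an isopropenyl group on C5 and an unsubstituted C6.
- It has three stereocentres, C1 (R), C2 (R) and C5 (S). The acid chain, the aryloxymethyl arm and the isopropenyl group lie on one face and the C1 methyl on the other, so C1 and C2 are contiguous and C5 is remote (1,4 to C2, 1,3 to C1).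
- The sensitive parts are the coumarin lactone (opened by hydroxide, and a Michael acceptor), the C5–H, which is allylic to both alkenes and can isomerise into conjugation under acid, base or hydrogen abstraction, and the ring alkene next to the C2 stereocentre.
- The hard part is the quaternary C1 beside C2 with its larger substituent cis to the C2 arm: a reagent adding to C1 from outside prefers the face away from that arm and would place the chain trans.
- The second difficulty is that C5 must be correlated with the C1/C2 pair although no functional group links them in the final molecule.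
- The strategy rests on one feature. Because the C1 chain and the C2 CH2O group are cis, the chain carbonyl and the CH2O oxygen can be joined into a seven-membered lactone (C1, CH2, CH2, C=O, O, CH2, C2) cis-fused to the carbocycle. The C1–CH2 bond can then be made from within, by a C1 radical reaching an acrylate held on the C2 oxygen.

## Retrosynthetic reasoning

**Acid and aryl ether.** Target 19 comes from methyl ester 18 by ester cleavage, and 18 from hydroxy ester 16 and umbelliferone 17 by cutting the CH2–O(aryl) bond. The coumarin thus enters last, as a commercial phenol, and never meets the radical or organometallic steps. The forward reactions must etherify a hindered primary carbon without base and then free the acid while returning the coumarin ring intact.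

**Ring-opened ester to lactone.** Hydroxy ester 16 is the methanolysis product of lactone 15. Reconnecting the ester oxygen to the C2 CH2 group turns the problem of placing a chain cis to a neighbouring arm into the closure of a ring.

**Key disconnection.** The C1–CH2 bond of 15 is cut, giving a tertiary C1 radical and an acrylate ester on the C2 oxygen, that is cesium oxalate 14.
- This is the one C–C bond at the quaternary centre whose formation the C2 arm can steer.
- A tertiary radical is a nucleophile well matched to an acrylate, and radical formation tolerates the crowding at C1.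
- The oxalate derives from a tertiary alcohol whose configuration need not be controlled, because the radical is planar.
- The forward reaction must close the seven-membered ring faster than the radical is consumed otherwise, and on the face of the tether.

**Ester C–O bonds.** Oxalate 14 goes back through methyl oxalate 13 to acrylate 12, and 12 to diol 10 and acryloyl chloride 11. The primary and tertiary hydroxyl groups of 10 are told apart by sterics alone, so no protecting group is needed.

**C2–CH2OH bond with allylic transposition.** Diol 10 is traced through stannylmethyl ether 8 to diol 7 by a [2,3]-sigmatropic shift from the C4 oxygen to C2. This moves the alkene from C2=C3 to C3=C4 and transfers the C4 configuration to C2 across one face. Since the C4 oxygen of 7 is cis to the C5 isopropenyl group, the cis relation of C2 and C5 is relayed from C5 through C4.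

**C4–H and C1–CH3 bonds.** Diol 7 comes from hydroxy enone 6 by hydride addition at C4 anti to the C5 substituent. Enone 6 comes from ketal alcohol 5 by ketal hydrolysis, and 5 from enone 4 by addition of a methyl nucleophile to the C1 carbonyl. The two carbonyl carbons of a quinone are thus used one after the other, kept apart by the ketal.

**C5–isopropenyl bond.** Enone 4 is cut to dienone 2 and boronate 3 by enantioselective conjugate addition to the unsubstituted enone arm. This is the only stereocentre set by a catalyst; every other one derives from it. Dienone 2 comes from phenol 1 by oxidative dearomatisation.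

## Alternatives that were turned down

**Alternative 1:** The carbocycle is cut at C1–C6 and C2–C3. In the forward direction the 2-siloxy diene A1 adds to the C1-methyl menthyloxy butenolide A2 in a Diels–Alder reaction to give the cis-fused bicyclic acetal lactone A3. In A3 the lactone carbonyl is the future CH2O carbon on C2 and the acetal carbon is the first carbon of the acid chain.
- For: one cycloaddition of a known type builds the ring, the quaternary C1 and the cis C1/C2 relation (fixed by the cis ring fusion of the dienophile), with absolute control from the acetal auxiliary. On precedent for the key bond formation it is stronger than the radical closure to 15.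
- Against: the dienophile carbon that becomes C1 is fully substituted, so the cycloaddition should be sluggish. C5 emerges as a silyl enol ether without a stereocentre and C3 as an sp3 methine. After the key step the alkene must therefore be moved to C3=C4 (for example by a Saegusa-type oxidation and later adjustment), and the isopropenyl group placed on C5 cis to C2 with nothing nearby to direct it. The acetal carbon must also be extended by two carbons and the lactone reduced.
- Comparison: the chosen route fixes C5 first, by catalysis, and relays it to C2 and then C1, and needs only three steps after its key step. The alternative needs a longer sequence after its key step and leaves C5 weakly controlled.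

**Alternative 2:** The C1–CH3 and C2–CH2OH bonds are cut. Forward, a methyl cuprate adds to C1 of enone A4 and the resulting enolate is trapped at C2 by a one-carbon aldehyde electrophile to give hydroxymethyl ketone A5.
- For: both reactions are standard. A cuprate adds anti to the C5 substituent of a 5-substituted cyclohexenone, which puts the methyl trans to the isopropenyl group as required, and two bonds form in one flask. On precedent this is clearly stronger than the chosen key step.
- Against: a cuprate addition that creates a quaternary centre usually needs a silyl chloride, which delivers a silyl enol ether instead of a free enolate, so the trapping becomes a separate Mukaiyama-type aldol. C2 then sits alpha to a ketone beside the new quaternary carbon; its configuration depends on kinetic approach anti to the new axial methyl and can be lost by enolisation, retro-aldol or dehydration. The C3 ketone must still be turned into the C3 methyl and the C3=C4 alkene (regioselective enol triflate away from C2, then methyl coupling). The masked aldehyde must be freed with acid and oxidised, and the absolute configuration at C5 of A4 needs its own source.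
- Comparison: the step count is no shorter. The chosen route sets C2 by a suprafacial sigmatropic shift on a carbon that is never alpha to a carbonyl, and has the C3 methyl and the alkene in place from the first step.

**Alternative 3:** The two bonds of a temporary bridge are cut. Forward, the cyclohexa-1,3-diene A6 (diene C2=C3–C4=C5), whose C1 acid chain ends in an enol ester dienophile, cyclises in an intramolecular Diels–Alder reaction to the tricyclic lactone aldehyde A7. A later Grob fragmentation of the two-carbon bridge releases the isopropenyl group on C5 and a formyl group on C2.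
- For: all three stereocentres are related in one step (the bridge makes C2 and C5 cis, the tether makes C1 and C2 cis), and the bridge carbons end up as the isopropenyl group and the CH2O carbon. In stereochemical economy it is stronger than the chosen route.
- Against: the absolute configuration must come from the quaternary C1 of A6, a 5,5-disubstituted cyclohexadiene that is hard to make in enantioenriched form and prone to 1,5-hydrogen shifts at cycloaddition temperatures. The dienophile is a trisubstituted push–pull alkene that must form a quaternary carbon, and it is tethered through an ester that has to adopt its s-cis rotamer to close a seven-membered lactone. After fragmentation a beta,gamma-unsaturated aldehyde on C2, epimerisable and prone to conjugation, has to be reduced at once.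
- Comparison: the ester-rotamer handicap is shared with the chosen key step. There, however, only one bond forms through an early transition state, the precursor is reached by known reactions, and the absolute configuration comes from a catalytic step.

Key step: step 10

Assumption: the sense of induction of the rhodium/BINAP catalyst on dienone 2 is taken to be that established for cyclohex-2-enone, which calls for (R)-BINAP; if the ketal reverses it, (S)-BINAP is used instead.

Remark: the methyl addition in step 3 may give some of the C1 epimer. It need not be removed, because C1 becomes a planar radical in step 10; the major epimer is drawn.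

## Route

Step 1
Reactants: 1 4-methoxy-3-methylphenol
Product: 2 4,4-dimethoxy-3-methylcyclohexa-2,5-dien-1-one
Conditions: PhI(OAc)2 (1.1 equiv.), MeOH, 0 °C to rt
Reagents that add atoms: methanol, CO
Why: Oxidative dearomatisation of a para-methoxyphenol with a hypervalent iodine reagent; methanol traps the oxidised ring at the methoxy-bearing carbon to give the quinone monoketal. No stereocentre is formed.

Step 2
Reactants: 2 4,4-dimethoxy-3-methylcyclohexa-2,5-dien-1-one; 3 isopropenylboronic acid pinacol ester
Product: 4 (5R)-4,4-dimethoxy-3-methyl-5-(prop-1-en-2-yl)cyclohex-2-en-1-one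
Conditions: [RhCl(C2H4)2]2 (1.5 mol %), (R)-BINAP (3.3 mol %), aq. KOH (0.2 equiv.), 1,4-dioxane/H2O (10:1), 40 °C
Reagents that add atoms: none
Why: Rhodium/BINAP-catalysed asymmetric conjugate addition of an alkenylboron reagent (Hayashi–Miyaura type); only the C5=C6 enone arm reacts because the C3 methyl blocks the other beta-carbon. The chiral rhodium alkenyl species selects the enone face and sets C5, the stereocentre from which all others are derived.

Step 3
Reactants: 4 (5R)-4,4-dimethoxy-3-methyl-5-(prop-1-en-2-yl)cyclohex-2-en-1-one
Product: 6 (4R,6R)-4-hydroxy-2,4-dimethyl-6-(prop-1-en-2-yl)cyclohex-2-en-1-one, via tertiary alcohol ketal 5 (not isolated)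
Conditions: MeMgBr (1.5 equiv.), CeCl3 (1.5 equiv.), THF, −78 °C; then 1 M aq. HCl, 0 °C, 15 min
Reagents that add atoms: methylmagnesium bromide, C[Mg]Br; water, O
Why: CeCl3-promoted 1,2-addition of the Grignard reagent to the C1 carbonyl, expected mainly anti to the C5 isopropenyl group (conjugate addition is blocked by the fully substituted C3). In cold dilute acid the allylic ketal ionises far faster than the tertiary alcohol and hydrolyses to the C4 enone, after which the hydroxyl is deactivated towards ionisation.

Step 4
Reactants: 6 (4R,6R)-4-hydroxy-2,4-dimethyl-6-(prop-1-en-2-yl)cyclohex-2-en-1-one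
Product: 7 (1R,4S,5R)-1,3-dimethyl-5-(prop-1-en-2-yl)cyclohex-2-ene-1,4-diol
Conditions: i-Bu2AlH (3 equiv.), CH2Cl2, −78 °C; aq. potassium sodium tartrate
Reagents that add atoms: none
Why: 1,2-Reduction of the enone by a bulky aluminium hydride, which does not reduce enones in the 1,4 sense. Hydride should enter C4 from the face opposite the neighbouring C5 isopropenyl group, giving the C4 hydroxyl cis to it.

Step 5
Reactants: 7 (1R,4S,5R)-1,3-dimethyl-5-(prop-1-en-2-yl)cyclohex-2-ene-1,4-diol
Product: 8 (1R,4S,5R)-1,3-dimethyl-5-(prop-1-en-2-yl)-4-[(tributylstannyl)methoxy]cyclohex-2-en-1-ol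
Conditions: KH (1.05 equiv.), THF, 0 °C; Bu3SnCH2I (1.1 equiv.), 0 °C to rt
Reagents that add atoms: tributyl(iodomethyl)stannane, CCCC[Sn](CCCC)(CCCC)CI
Why: Williamson etherification, the first stage of the Still–Wittig sequence. With one equivalent of KH the more acidic secondary allylic hydroxyl is deprotonated preferentially, and its alkoxide is also the better nucleophile compared with the tertiary one.

Step 6
Reactants: 8 (1R,4S,5R)-1,3-dimethyl-5-(prop-1-en-2-yl)-4-[(tributylstannyl)methoxy]cyclohex-2-en-1-ol
Product: 10 (1R,2R,5S)-2-(hydroxymethyl)-1,3-dimethyl-5-(prop-1-en-2-yl)cyclohex-3-en-1-ol, via lithiomethyl ether dianion 9 (not isolated)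
Conditions: n-BuLi (2.5 equiv.), THF, −78 °C to −20 °C; then H2O
Reagents that add atoms: none
Why: Tin–lithium exchange gives the alpha-alkoxymethyllithium, which undergoes the [2,3]-Wittig (Still–Wittig) rearrangement. The shift is suprafacial, so the CH2OH group arrives at C2 on the face that carried the C4 oxygen, cis to the C5 isopropenyl group, while the alkene moves to C3=C4.

Step 7
Reactants: 10 (1R,2R,5S)-2-(hydroxymethyl)-1,3-dimethyl-5-(prop-1-en-2-yl)cyclohex-3-en-1-ol; 11 acryloyl chloride
Product: 12 [(1R,4S,6R)-6-hydroxy-2,6-dimethyl-4-(prop-1-en-2-yl)cyclohex-2-en-1-yl]methyl prop-2-enoate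
Conditions: 11 (1.05 equiv.), Et3N (1.5 equiv.), CH2Cl2, −78 °C to 0 °C
Reagents that add atoms: none
Why: Chemoselective acylation of the primary alcohol; the hindered tertiary C1 hydroxyl does not react at low temperature.

Step 8
Reactants: 12 [(1R,4S,6R)-6-hydroxy-2,6-dimethyl-4-(prop-1-en-2-yl)cyclohex-2-en-1-yl]methyl prop-2-enoate
Product: 13 methyl (1R,2R,5S)-2-(acryloyloxymethyl)-1,3-dimethyl-5-(prop-1-en-2-yl)cyclohex-3-en-1-yl oxalate
Conditions: ClC(O)CO2Me (1.5 equiv.), Et3N (2 equiv.), DMAP (0.2 equiv.), CH2Cl2, 0 °C to rt
Reagents that add atoms: methyl chlorooxoacetate, COC(=O)C(=O)Cl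
Why: DMAP-catalysed acylation of the tertiary alcohol by a highly electrophilic acid chloride, the standard entry to tertiary alkyl oxalates.

Step 9
Reactants: 13 methyl (1R,2R,5S)-2-(acryloyloxymethyl)-1,3-dimethyl-5-(prop-1-en-2-yl)cyclohex-3-en-1-yl oxalate
Product: 14 cesium 2-{[(1R,2R,5S)-2-(acryloyloxymethyl)-1,3-dimethyl-5-(prop-1-en-2-yl)cyclohex-3-en-1-yl]oxy}-2-oxoacetate
Conditions: CsOH·H2O (1.0 equiv.), THF/H2O, 0 °C; concentrate
Reagents that add atoms: cesium hydroxide, [Cs+].[OH-]
Why: The methyl oxalate carbonyl is activated by the adjacent carbonyl and is saponified far faster than the acrylate or the shielded tert-alkyl oxalate ester. One equivalent of hydroxide at 0 °C should therefore cleave only that ester.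

Step 10
Reactants: 14 cesium 2-{[(1R,2R,5S)-2-(acryloyloxymethyl)-1,3-dimethyl-5-(prop-1-en-2-yl)cyclohex-3-en-1-yl]oxy}-2-oxoacetate
Product: 15 (5aR,7S,9aR)-5a,9-dimethyl-7-(prop-1-en-2-yl)-4,5,5a,6,7,9a-hexahydro-2-benzoxepin-3(1H)-one
Conditions: [Ir(dF(CF3)ppy)2(dtbbpy)]PF6 (2 mol %), DME/DMF (3:1), H2O (10 equiv.), blue LEDs, 60 °C, syringe-pump addition of 14, final 0.002 M
Reagents that add atoms: none
Why: Proposed new method: the excited trivalent-iridium photocatalyst oxidises the oxalate carboxylate, two molecules of CO2 are lost and a nucleophilic tertiary radical forms at C1; it adds to the terminal carbon of the tethered acrylate, and the alpha-ester radical is reduced by the divalent iridium formed in the first electron transfer and protonated by water. The closest known reaction type is the intermolecular photoredox Giese addition of tertiary radicals from cesium alkyl oxalates to acrylates; closure of a lactone ring through the ester tether has not been shown. The ring closes in the 7-endo-trig mode, not because a 6-exo closure is out of reach but because attack at the acrylate alpha-carbon is polarity-mismatched and would give an unstabilised primary radical, whereas beta-attack gives the alpha-ester radical. The one new stereocentre, C1, is set by the tether: the C2 arm sits pseudoaxial between the C1 and C3 methyl groups (allylic 1,2-strain), parallel to the C1 p-orbital, so the acrylate reaches only the lobe on its own face and the ring fusion should be cis, while the C1 configuration of 14 is erased in the planar radical. The step needs the closure to beat intermolecular Giese addition and hydrogen abstraction although the ester must turn into its less stable s-cis rotamer; slow addition at high dilution, a polar aqueous medium that narrows the rotamer gap, and 60 °C are meant to secure this. The C3=C4 and isopropenyl alkenes are unactivated and should not trap the nucleophilic radical.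

Step 11
Reactants: 15 (5aR,7S,9aR)-5a,9-dimethyl-7-(prop-1-en-2-yl)-4,5,5a,6,7,9a-hexahydro-2-benzoxepin-3(1H)-one
Product: 16 methyl 3-[(1R,2R,5S)-2-(hydroxymethyl)-1,3-dimethyl-5-(prop-1-en-2-yl)cyclohex-3-en-1-yl]propanoate
Conditions: K2CO3 (0.2 equiv.), MeOH, 0 °C to rt; AcOH quench
Reagents that add atoms: methanol, CO
Why: Base-catalysed methanolysis of the strained seven-membered lactone in methanol as solvent frees the primary alcohol and gives the methyl ester. No stereocentre is touched.

Step 12
Reactants: 16 methyl 3-[(1R,2R,5S)-2-(hydroxymethyl)-1,3-dimethyl-5-(prop-1-en-2-yl)cyclohex-3-en-1-yl]propanoate; 17 umbelliferone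
Product: 18 methyl 3-[(1R,2R,5S)-1,3-dimethyl-2-{[(2-oxo-2H-chromen-7-yl)oxy]methyl}-5-(prop-1-en-2-yl)cyclohex-3-en-1-yl]propanoate
Conditions: 17 (1.5 equiv.), PPh3 (1.5 equiv.), DIAD (1.5 equiv.), THF, 0 °C to rt (50 °C if slow)
Reagents that add atoms: none
Why: Mitsunobu etherification; the acidic phenol is alkylated by the alkoxyphosphonium ion of the primary alcohol. Substitution occurs at a CH2 group, so no stereocentre is involved, and the neutral conditions spare the ester and both alkenes.

Step 13
Reactants: 18 methyl 3-[(1R,2R,5S)-1,3-dimethyl-2-{[(2-oxo-2H-chromen-7-yl)oxy]methyl}-5-(prop-1-en-2-yl)cyclohex-3-en-1-yl]propanoate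
Product: 19 3-[(1R,2R,5S)-1,3-dimethyl-2-{[(2-oxo-2H-chromen-7-yl)oxy]methyl}-5-(prop-1-en-2-yl)cyclohex-3-en-1-yl]propanoic acid
Conditions: LiOH·H2O (3 equiv.), THF/H2O (3:1), rt, dark; then 1 M HCl to pH 2
Reagents that add atoms: lithium hydroxide, [Li+].[OH-]
Why: Saponification of the methyl ester. Hydroxide may also open the coumarin lactone to the cis-2-hydroxycinnamate, which closes again spontaneously on acidification, so the coumarin is restored together with the free acid.

## Compound list

1 | 4-methoxy-3-methylphenol | COc1ccc(O)cc1C | starting material
2 | 4,4-dimethoxy-3-methylcyclohexa-2,5-dien-1-one | COC1(OC)C=CC(=O)C=C1C | intermediate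
3 | isopropenylboronic acid pinacol ester | C=C(C)B1OC(C)(C)C(C)(C)O1 | starting material
4 | (5R)-4,4-dimethoxy-3-methyl-5-(prop-1-en-2-yl)cyclohex-2-en-1-one | C=C(C)[C@@H]1C(OC)(OC)C(C)=CC(=O)C1 | intermediate
5 | (1R,5R)-4,4-dimethoxy-1,3-dimethyl-5-(prop-1-en-2-yl)cyclohex-2-en-1-ol | C=C(C)[C@@H]1C(OC)(OC)C(C)=C[C@](C)(O)C1 | intermediate
6 | (4R,6R)-4-hydroxy-2,4-dimethyl-6-(prop-1-en-2-yl)cyclohex-2-en-1-one | C=C(C)[C@@H]1C(=O)C(C)=C[C@](C)(O)C1 | intermediate
7 | (1R,4S,5R)-1,3-dimethyl-5-(prop-1-en-2-yl)cyclohex-2-ene-1,4-diol | C=C(C)[C@@H]1[C@H](O)C(C)=C[C@](C)(O)C1 | intermediate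
8 | (1R,4S,5R)-1,3-dimethyl-5-(prop-1-en-2-yl)-4-[(tributylstannyl)methoxy]cyclohex-2-en-1-ol | C=C(C)[C@@H]1[C@H](OC[Sn](CCCC)(CCCC)CCCC)C(C)=C[C@](C)(O)C1 | intermediate
9 | lithium (1R,4S,5R)-4-(lithiomethoxy)-1,3-dimethyl-5-(prop-1-en-2-yl)cyclohex-2-en-1-olate | C=C(C)[C@@H]1[C@H](OC[Li])C(C)=C[C@](C)(O[Li])C1 | intermediate
10 | (1R,2R,5S)-2-(hydroxymethyl)-1,3-dimethyl-5-(prop-1-en-2-yl)cyclohex-3-en-1-ol | C=C(C)[C@@H]1C=C(C)[C@H](CO)[C@](C)(O)C1 | intermediate
11 | acryloyl chloride | C=CC(=O)Cl | starting material
12 | [(1R,4S,6R)-6-hydroxy-2,6-dimethyl-4-(prop-1-en-2-yl)cyclohex-2-en-1-yl]methyl prop-2-enoate | C=C(C)[C@@H]1C=C(C)[C@H](COC(=O)C=C)[C@](C)(O)C1 | intermediate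
13 | methyl (1R,2R,5S)-2-(acryloyloxymethyl)-1,3-dimethyl-5-(prop-1-en-2-yl)cyclohex-3-en-1-yl oxalate | C=C(C)[C@@H]1C=C(C)[C@H](COC(=O)C=C)[C@](C)(OC(=O)C(=O)OC)C1 | intermediate
14 | cesium 2-{[(1R,2R,5S)-2-(acryloyloxymethyl)-1,3-dimethyl-5-(prop-1-en-2-yl)cyclohex-3-en-1-yl]oxy}-2-oxoacetate | C=C(C)[C@@H]1C=C(C)[C@H](COC(=O)C=C)[C@](C)(OC(=O)C(=O)[O-])C1.[Cs+] | intermediate
15 | (5aR,7S,9aR)-5a,9-dimethyl-7-(prop-1-en-2-yl)-4,5,5a,6,7,9a-hexahydro-2-benzoxepin-3(1H)-one (cis-fused seven-membered lactone) | C=C(C)[C@@H]1C=C(C)[C@@H]2COC(=O)CC[C@]2(C)C1 | intermediate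
16 | methyl 3-[(1R,2R,5S)-2-(hydroxymethyl)-1,3-dimethyl-5-(prop-1-en-2-yl)cyclohex-3-en-1-yl]propanoate | C=C(C)[C@@H]1C=C(C)[C@H](CO)[C@](C)(CCC(=O)OC)C1 | intermediate
17 | umbelliferone (7-hydroxy-2H-chromen-2-one) | O=c1ccc2ccc(O)cc2o1 | starting material
18 | methyl 3-[(1R,2R,5S)-1,3-dimethyl-2-{[(2-oxo-2H-chromen-7-yl)oxy]methyl}-5-(prop-1-en-2-yl)cyclohex-3-en-1-yl]propanoate | C=C(C)[C@@H]1C=C(C)[C@H](COc2ccc3ccc(=O)oc3c2)[C@](C)(CCC(=O)OC)C1 | intermediate
19 | 3-[(1R,2R,5S)-1,3-dimethyl-2-{[(2-oxo-2H-chromen-7-yl)oxy]methyl}-5-(prop-1-en-2-yl)cyclohex-3-en-1-yl]propanoic acid | C=C(C)[C@@H]1C=C(C)[C@H](COc2ccc3ccc(=O)oc3c2)[C@](C)(CCC(=O)O)C1 | target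

## Step count and least certain steps

Total: 13 steps. Longest linear sequence: 13 steps, from 1 to 19; compounds 3, 11 and 17 are bought.

**Step 10 (key step, proposed new method).**
- What may go wrong: the closure should be slow, because the ester has to rotate into its s-cis form before the acrylate can reach C1. Intermolecular Giese addition (oligomerisation) or hydrogen abstraction from the solvent by the C1 radical may then outrun lactone formation. The alpha-ester radical may also add onward to the C3=C4 or isopropenyl alkene before it is reduced. Loss of cis selectivity is the less likely failure.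
- Fallback (known chemistry, from 10 to 16): the ester tether is replaced by an ether tether that closes a five-membered ring. Diol 10 adds through its primary hydroxyl to methyl propiolate (N-methylmorpholine, CH2Cl2) to give the (E)-beta-alkoxyacrylate F1. The tertiary alcohol is converted as in steps 8 and 9 into the methyl oxalate F2 and the cesium oxalate F3. Under the same photocatalyst the C1 radical closes 5-exo-trig onto the alkoxy-bearing acrylate carbon, an established mode of radical cyclisation, giving the cis-fused bicyclic tetrahydrofuran ester F4 with the full three-carbon chain on C1. KN(SiMe3)2 (THF, −78 °C to −20 °C, AcOH quench at −78 °C) opens the ether ring by E1cB elimination to the hydroxy enoate F5. Conjugate reduction with [(Ph3P)CuH]6 in wet toluene then gives hydroxy ester 16, where the route is rejoined.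

**Step 5 (and with it step 6).**
- What may go wrong: etherification at the tertiary instead of the secondary oxygen, or incomplete etherification of the hindered secondary alkoxide. In step 6, a competing [1,2]-shift or simple protonation of the carbanion may occur, because the new bond forms at C2 beside the quaternary, alkoxide-bearing C1.
- Fallback (from 7 to 10): a carbamate-directed syn SN2′ substitution replaces both steps. Diol 7 reacts at its secondary hydroxyl with phenyl isocyanate to give the N-phenylcarbamate F6. Deprotonation (n-BuLi, 2 equiv.), CuI and (i-PrO)Me2SiCH2MgCl deliver the silylmethyl group to C2 on the face of the carbamate with allylic transposition, giving the silane F7. Tamao oxidation (KF, KHCO3, H2O2, THF/MeOH) then gives diol 10.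

**Step 4.**
- What may go wrong: poor facial selectivity, with axial hydride delivery giving the C4 epimer (hydroxyl trans to isopropenyl), which would place the CH2OH group on the wrong face in step 6.
- Fallback (from 6 to 7): reduction and inversion. Enone 6 is reduced with NaBH4 and CeCl3·7H2O in MeOH (Luche reduction), which should favour axial attack and give the trans diol F8. Mitsunobu inversion with 4-nitrobenzoic acid (PPh3, DIAD) gives the cis 4-nitrobenzoate F9; the tertiary hydroxyl does not take part. Methanolysis (K2CO3, MeOH) gives 7.

**Step 9.**
- What may go wrong: loss of the acrylate by saponification or by conjugate addition of hydroxide, if the rate gap to the methyl oxalate is smaller than expected.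
- Fallback (from 12 to 14): no hydroxide is used. Acrylate 12 is treated with excess oxalyl chloride (Et2O, 0 °C, argon stream) to give the chlorooxoacetate F10. After removal of the volatiles this is hydrolysed with aqueous CsHCO3 (2 equiv., THF, 0 °C) to cesium oxalate 14.

**Step 2.**
- What may go wrong: slow transmetalation or protodeboronation of the hindered alkenyl boronate, low enantioselectivity beside the ketal, or acid-promoted aromatisation of the product by loss of methanol.
- Fallback (from 2 to 4): copper-catalysed enantioselective conjugate addition of isopropenylmagnesium bromide (CuBr·SMe2, a chiral ferrocenyl diphosphine of the Josiphos type, t-BuOMe, −78 °C). This uses a different metal and a different class of nucleophile and makes no new intermediate.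

## Further compounds

F1 | step 10 | methyl (E)-3-alkoxyacrylate of the C2 hydroxymethyl group of 10 (tertiary C1 hydroxyl free) | C=C(C)[C@@H]1C=C(C)[C@H](CO/C=C/C(=O)OC)[C@](C)(O)C1
F2 | step 10 | methyl oxalate of the C1 tertiary alcohol of F1 | C=C(C)[C@@H]1C=C(C)[C@H](CO/C=C/C(=O)OC)[C@](C)(OC(=O)C(=O)OC)C1
F3 | step 10 | cesium oxalate of the C1 tertiary alcohol of F1 | C=C(C)[C@@H]1C=C(C)[C@H](CO/C=C/C(=O)OC)[C@](C)(OC(=O)C(=O)[O-])C1.[Cs+]
F4 | step 10 | cis-fused bicyclic tetrahydrofuran with a CH2CO2Me group on the new O–CH carbon (epimers at that carbon) | C=C(C)[C@@H]1C=C(C)[C@@H]2COC(CC(=O)OC)[C@]2(C)C1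
F5 | step 10 | methyl (E)-3-[2-(hydroxymethyl)-1,3-dimethyl-5-(prop-1-en-2-yl)cyclohex-3-en-1-yl]prop-2-enoate, ring configuration as in 16 | C=C(C)[C@@H]1C=C(C)[C@H](CO)[C@](C)(/C=C/C(=O)OC)C1
F6 | step 5 | N-phenylcarbamate of the C4 hydroxyl of 7 | C=C(C)[C@@H]1[C@H](OC(=O)Nc2ccccc2)C(C)=C[C@](C)(O)C1
F7 | step 5 | 2-[(isopropoxydimethylsilyl)methyl]-1,3-dimethyl-5-(prop-1-en-2-yl)cyclohex-3-en-1-ol, ring configuration as in 10 | C=C(C)[C@@H]1C=C(C)[C@H](C[Si](C)(C)OC(C)C)[C@](C)(O)C1
F8 | step 4 | C4 epimer of 7 (C4 hydroxyl trans to isopropenyl) | C=C(C)[C@@H]1[C@@H](O)C(C)=C[C@](C)(O)C1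
F9 | step 4 | 4-nitrobenzoate of the C4 hydroxyl of 7 | C=C(C)[C@@H]1[C@H](OC(=O)c2ccc(cc2)[N+](=O)[O-])C(C)=C[C@](C)(O)C1
F10 | step 9 | chlorooxoacetate of the C1 tertiary alcohol of 12 | C=C(C)[C@@H]1C=C(C)[C@H](COC(=O)C=C)[C@](C)(OC(=O)C(=O)Cl)C1
F0 | step 2 | none | none
A1 | alternative 1 | (E)-2-(tert-butyldimethylsilyloxy)penta-1,3-diene | C=C(O[Si](C)(C)C(C)(C)C)/C=C/C
A2 | alternative 1 | 5-menthyloxy-4-methylfuran-2(5H)-one | CC(C)[C@@H]1CC[C@@H](C)C[C@H]1O[C@@H]2OC(=O)C=C2C
A3 | alternative 1 | cis-fused bicyclic acetal lactone with C5 silyl enol ether and C3 methyl | CC(C)[C@@H]1CC[C@@H](C)C[C@H]1O[C@@H]2OC(=O)[C@H]3[C@@H](C)C=C(O[Si](C)(C)C(C)(C)C)C[C@@]23C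
A4 | alternative 2 | 3-[2-(1,3-dioxolan-2-yl)ethyl]-5-(prop-1-en-2-yl)cyclohex-2-en-1-one | C=C(C)[C@@H]1CC(=O)C=C(CCC2OCCO2)C1
A5 | alternative 2 | 3-[2-(1,3-dioxolan-2-yl)ethyl]-2-(hydroxymethyl)-3-methyl-5-(prop-1-en-2-yl)cyclohexan-1-one | C=C(C)[C@@H]1CC(=O)[C@H](CO)[C@](C)(CCC2OCCO2)C1
A6 | alternative 3 | (E)-2-methyl-3-oxoprop-1-en-1-yl 3-(1,3-dimethylcyclohexa-2,4-dien-1-yl)propanoate | O=C/C(C)=C/OC(=O)CC[C@@]1(C)C=C(C)C=CC1
A7 | alternative 3 | tricyclic lactone aldehyde with the temporary two-carbon bridge | O=C[C@]1(C)[C@@H]2C=C(C)[C@@H]3[C@H]1OC(=O)CC[C@]3(C)C2
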